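**Strategy**

Both caffeoyl arms are cut at the bond between Cβ of the propenoate and the ring carbon para to one catechol oxygen. The feature exploited is that O5 and O5' of the two cyclohexane rings each carry a three-carbon acyl group whose Cα=Cβ double bond ends at an aryl ring, so each arm is an O-bound acrylate plus an aryl halide. A single twofold Mizoroki–Heck arylation therefore forms both aryl–Cβ bonds and both E alkenes while leaving the eight ring stereocentres alone. Its substrate is the dimer of two (+)-quinate rings joined by the C7–O1' ester, with acetonides on O3/O4 and O3'/O4', a tert-butyl ester at C7', free O1–H and acrylates on O5 and O5'.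

Key step: step 16

Remark on the chemistry: the stereodescriptors of the target show both cyclohexane rings to be (+)-quinic acid units, the mirror image of the natural (−)-acid [O1, O3 and O4 on one ring face, O5 and C7 on the other; (1R,3S,4R,5S) in the free acid]; the (+)-acid is assumed not to be an article of commerce, so the rings are built from (S)-lactic acid. Quinic acid locants are used throughout (C1 quaternary, C7 carboxyl carbon), with primes for the unit that keeps the free acid; "(+)-quinoyl" is the C7 acyl group.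

**Route**

Step 1
Reactants: 1 (S)-lactic acid; 2 pivalaldehyde
Product: 3 (2S,5S)-2-tert-butyl-5-methyl-1,3-dioxolan-4-one
Conditions: TsOH·H2O (cat.), H2SO4 (cat.), pentane, reflux, Dean–Stark; crystallisation from pentane/Et2O at −78 °C
Reagents that add atoms: none
Why: Acid-catalysed acetalisation of the α-hydroxy acid under water removal should give mainly the cis dioxolanone, the new acetal centre C2 being set (S) under thermodynamic control by the lactate centre, and crystallisation should remove the trans isomer.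

Step 2
Reactants: 3 (2S,5S)-2-tert-butyl-5-methyl-1,3-dioxolan-4-one
Product: 5 (2S)-2-tert-butyl-5-methylidene-1,3-dioxolan-4-one, via bromide 4 (not isolated)
Conditions: NBS, AIBN (cat.), PhCF3, 80 °C; then Et3N, 0 °C to rt
Reagents that add atoms: none
Why: Wohl–Ziegler radical bromination at the tertiary C5–H followed by amine-mediated E2 loss of HBr should give the exocyclic alkene, with the acetal centre C2 untouched and now the only carrier of chirality.

Step 3
Reactants: 5 (2S)-2-tert-butyl-5-methylidene-1,3-dioxolan-4-one; 6 buta-1,3-diene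
Product: 7 (2S,5R)-2-tert-butyl-1,3-dioxaspiro[4.5]dec-7-en-4-one
Conditions: 6 (excess), BHT (cat.), toluene, sealed tube, 100 °C
Reagents that add atoms: none
Why: Diels–Alder cycloaddition of the s-cis-locked α-acyloxyacrylate with a symmetrical diene has no regio- or endo/exo issue, and approach of the diene to the alkene face opposite the tert-butyl group should set the spiro centre (5R), which becomes C1 of the quinate ring.

Step 4
Reactants: 7 (2S,5R)-2-tert-butyl-1,3-dioxaspiro[4.5]dec-7-en-4-one
Product: 9 (1R,4S,5S)-1-hydroxy-4-iodo-6-oxabicyclo[3.2.1]octan-7-one, via hydroxy acid 8 (not isolated)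
Conditions: LiOH, THF/H2O, 0 °C to rt; THF removed; then NaHCO3 (buffer), I2, KI, H2O/CH2Cl2, 0 °C to rt, dark
Reagents that add atoms: lithium hydroxide, [Li+].[OH-]; iodine, II
Why: Saponification of the acylal-type lactone frees the carboxylate and the tertiary hydroxyl, and iodolactonisation (anti addition, the carboxylate attacking the nearer alkene carbon to close the five-membered lactone) sets the C–O and C–I centres relative to C1 because the carboxylate can reach the iodonium ion only from its own ring face.

Step 5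
Reactants: 9 (1R,4S,5S)-1-hydroxy-4-iodo-6-oxabicyclo[3.2.1]octan-7-one
Product: 10 (1R,5S)-1-hydroxy-6-oxabicyclo[3.2.1]oct-3-en-7-one
Conditions: DBU, toluene, 80 °C
Reagents that add atoms: none
Why: E2 dehydroiodination should take the only antiperiplanar hydrogen, the one on C3, so the alkene forms at C3=C4 away from the lactone oxygen and no stereocentre is disturbed.

Step 6
Reactants: 10 (1R,5S)-1-hydroxy-6-oxabicyclo[3.2.1]oct-3-en-7-one
Product: 11 (1R,3S,4S,5S)-1,3,4-trihydroxy-6-oxabicyclo[3.2.1]octan-7-one [(+)-quinic acid 1,5-lactone]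
Conditions: OsO4 (2 mol%), NMO, acetone/H2O, rt
Reagents that add atoms: N-methylmorpholine N-oxide, C[N+]1([O-])CCOCC1; water, O (the oxygen atoms reach the alkene through OsO4, O=[Os](=O)(=O)=O)
Why: Catalytic OsO4 syn-dihydroxylation should occur on the open face of the cyclohexene opposite the lactone bridge, which places O3 and O4 cis to each other and trans to O5.

Step 7
Reactants: 11 (+)-quinic acid 1,5-lactone
Product: 12 3,4-O-isopropylidene-(+)-quinic acid 1,5-lactone
Conditions: 2,2-dimethoxypropane, TsOH·H2O (cat.), acetone, rt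
Reagents that add atoms: 2,2-dimethoxypropane, COC(C)(C)OC
Why: Acid-catalysed transketalisation should engage only the cis-vicinal O3/O4 diol, since the bridgehead tertiary hydroxyl has no partner.

Step 8
Reactants: 12 3,4-O-isopropylidene-(+)-quinic acid 1,5-lactone
Product: 13 3,4-O-isopropylidene-(+)-quinic acid
Conditions: LiOH, THF/H2O, 0 °C; then 1 M HCl to pH 3, 0 °C, EtOAc extraction
Reagents that add atoms: lithium hydroxide, [Li+].[OH-]
Why: Saponification of the strained γ-lactone by acyl–oxygen cleavage touches no stereocentre, and cold, brief acidification should avoid relactonisation and acetonide loss.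

Step 9
Reactants: 13 3,4-O-isopropylidene-(+)-quinic acid
Product: 15 1,5-bis-O-(triethylsilyl)-3,4-O-isopropylidene-(+)-quinic acid, via tris-silyl compound 14 (not isolated)
Conditions: Et3SiOTf (3.5 equiv), 2,6-lutidine, CH2Cl2, −78 to 0 °C; then K2CO3 (cat.), THF/H2O, 0 °C; pH 5 buffer work-up
Reagents that add atoms: triethylsilyl trifluoromethanesulfonate, CC[Si](CC)(CC)OS(=O)(=O)C(F)(F)F
Why: Silyl triflate silylation should cover the secondary O5–H, the hindered tertiary O1–H and the acid, and mild aqueous base should then hydrolyse only the labile silyl ester.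

Step 10
Reactants: 13 3,4-O-isopropylidene-(+)-quinic acid
Product: 16 tert-butyl 3,4-O-isopropylidene-(+)-quinate
Conditions: O-tert-butyl-N,N'-diisopropylisourea (3 equiv), CH2Cl2, rt
Reagents that add atoms: O-tert-butyl-N,N'-diisopropylisourea, CC(C)NC(=NC(C)C)OC(C)(C)C
Why: tert-Butyl transfer from the protonated isourea to the carboxylate (isourea esterification) needs neither acid catalyst nor heat, so the two hydroxyls should not be alkylated and neither lactonisation nor acetonide loss is expected.

Step 11
Reactants: 16 tert-butyl 3,4-O-isopropylidene-(+)-quinate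
Product: 17 tert-butyl 3,4-O-isopropylidene-5-O-(triethylsilyl)-(+)-quinate
Conditions: Et3SiCl (1.1 equiv), imidazole, CH2Cl2, 0 °C
Reagents that add atoms: chlorotriethylsilane, CC[Si](Cl)(CC)CC
Why: Silylation with the silyl chloride and imidazole should take the secondary O5–H only, the tertiary O1–H next to the ester being too hindered under these conditions.

Step 12
Reactants: 15 1,5-bis-O-(triethylsilyl)-3,4-O-isopropylidene-(+)-quinic acid; 17 tert-butyl 3,4-O-isopropylidene-5-O-(triethylsilyl)-(+)-quinate
Product: 20 tert-butyl 1'-O-[1,5-bis-O-(triethylsilyl)-3,4-O-isopropylidene-(+)-quinoyl]-3',4'-O-isopropylidene-5'-O-(triethylsilyl)-(+)-quinate, via acid chloride 18 (not isolated), via lithium alkoxide 19 (not isolated)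
Conditions: 15, 1-chloro-N,N,2-trimethylprop-1-en-1-amine, CH2Cl2, 0 °C to rt; 17, LiN(SiMe3)2, THF, −78 °C; then 18 (1.3 equiv) added, −78 °C to rt
Reagents that add atoms: none
Why: Acylation of a lithium tertiary alkoxide by an acid chloride is the established way to esters of tertiary alcohols with hindered acids, the acid chloride being formed under neutral conditions so that silyl ethers and acetonide survive, and neither quaternary C1 centre can epimerise.

Step 13
Reactants: 20 tris-silylated dimer
Product: 21 tert-butyl 1'-O-[3,4-O-isopropylidene-(+)-quinoyl]-3',4'-O-isopropylidene-(+)-quinate (O1–H, O5–H and O5'–H free)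
Conditions: HF·pyridine, pyridine, THF, 0 °C to rt
Reagents that add atoms: none
Why: Fluoride-driven Si–O cleavage buffered with pyridine should remove all three triethylsilyl groups while the acetonides, the tert-butyl ester and the interunit ester remain.

Step 14
Reactants: 21 triol dimer; 22 acryloyl chloride
Product: 23 tert-butyl 5'-O-acryloyl-1'-O-[5-O-acryloyl-3,4-O-isopropylidene-(+)-quinoyl]-3',4'-O-isopropylidene-(+)-quinate
Conditions: 22 (2.6 equiv), i-Pr2NEt, DMAP (cat.), BHT (trace), CH2Cl2, −20 to 0 °C
Reagents that add atoms: none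
Why: O-Acylation with a small, reactive acid chloride under nucleophilic catalysis should esterify the two secondary hydroxyls O5–H and O5'–H, whereas the tertiary O1–H is too hindered to react at low temperature.

Step 15
Reactants: 24 4-bromocatechol
Product: 25 5-bromo-2,2-dimethyl-1,3-benzodioxole
Conditions: 2,2-dimethoxypropane, TsOH·H2O (cat.), toluene, reflux, MeOH removed over 4 Å molecular sieves
Reagents that add atoms: 2,2-dimethoxypropane, COC(C)(C)OC
Why: Acid-catalysed ketalisation of the catechol, driven by removal of methanol, masks both phenols as one ketal that is inert to palladium and amine base and falls off in the final acid treatment.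

Step 16
Reactants: 23 bis-acrylate dimer; 25 5-bromo-2,2-dimethyl-1,3-benzodioxole
Product: 26 tert-butyl 5'-O-[(E)-3-(2,2-dimethyl-1,3-benzodioxol-5-yl)prop-2-enoyl]-1'-O-{5-O-[(E)-3-(2,2-dimethyl-1,3-benzodioxol-5-yl)prop-2-enoyl]-3,4-O-isopropylidene-(+)-quinoyl}-3',4'-O-isopropylidene-(+)-quinate
Conditions: 25 (2.6 equiv), Pd2(dba)3 (5 mol%), [(t-Bu)3PH]BF4 (20 mol%), Cy2NMe (3 equiv), 1,4-dioxane, rt to 45 °C
Reagents that add atoms: none
Why: Oxidative addition of each equivalent of 25 to the zerovalent palladium–P(t-Bu)3 species gives an arylpalladium bromide that binds an acrylate C=C of 23, inserts syn with the aryl group going to the unsubstituted terminal carbon (Cβ), rotates about the new Cα–Cβ single bond and undergoes syn β-hydride elimination, after which Cy2NMe takes up HBr and regenerates the catalyst. The closest known reaction type is the mild, bulky-phosphine-ligated Mizoroki–Heck arylation of simple acrylate esters with electron-rich aryl bromides. No ring is closed and no stereocentre is created; the eight ring stereocentres lie remote from the reacting alkenes and are not touched. The step needs β-regiochemistry, secured by the polarisation of the acrylate and the steric preference of the aryl group for the CH2 terminus, and E geometry, secured by elimination through the conformer with aryl anti to the ester. Twofold mono-arylation should hold because the β-aryl acrylate products insert far more slowly than terminal acrylates, and the free tertiary O1–H, the ketals and the esters are inert to the hindered amine.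

Step 17
Reactants: 26 protected bis-caffeoyl dimer
Product: 27 5'-O-caffeoyl-1'-O-[5-O-caffeoyl-(+)-quinoyl]-(+)-quinic acid (CNP0107948.2)
Conditions: TFA/H2O (9:1), 0 °C to rt; evaporation; reversed-phase chromatography
Reagents that add atoms: none
Why: Acidolysis should hydrolyse the four isopropylidene ketals and cleave the tert-butyl ester by alkyl–oxygen fission in one operation, while the caffeoyl esters and the interunit ester stay (ionisation at C1' would place a cation next to a carboxyl group) and the absence of base avoids acyl migration.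

**Compound list**

1 | (S)-lactic acid | C[C@H](O)C(=O)O | starting material
2 | pivalaldehyde | CC(C)(C)C=O | starting material
3 | (2S,5S)-2-tert-butyl-5-methyl-1,3-dioxolan-4-one | C[C@@H]1O[C@H](C(C)(C)C)OC1=O | intermediate
4 | (2R,5R)-5-bromo-2-tert-butyl-5-methyl-1,3-dioxolan-4-one | C[C@]1(Br)O[C@H](C(C)(C)C)OC1=O | intermediate
5 | (2S)-2-tert-butyl-5-methylidene-1,3-dioxolan-4-one | C=C1O[C@H](C(C)(C)C)OC1=O | intermediate
6 | buta-1,3-diene | C=CC=C | starting material
7 | (2S,5R)-2-tert-butyl-1,3-dioxaspiro[4.5]dec-7-en-4-one | O=C1O[C@@H](C(C)(C)C)O[C@]12CC=CCC2 | intermediate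
8 | (1R)-1-hydroxycyclohex-3-ene-1-carboxylic acid (lithium salt in solution) | O[C@@]1(C(=O)O)CC=CCC1 | intermediate
9 | (1R,4S,5S)-1-hydroxy-4-iodo-6-oxabicyclo[3.2.1]octan-7-one | O[C@]12C[C@H](OC1=O)[C@@H](I)CC2 | intermediate
10 | (1R,5S)-1-hydroxy-6-oxabicyclo[3.2.1]oct-3-en-7-one | O[C@]12C[C@H](OC1=O)C=CC2 | intermediate
11 | (1R,3S,4S,5S)-1,3,4-trihydroxy-6-oxabicyclo[3.2.1]octan-7-one, (+)-quinic acid 1,5-lactone | O[C@]12C[C@H](OC1=O)[C@@H](O)[C@@H](O)C2 | intermediate
12 | 3,4-O-isopropylidene-(+)-quinic acid 1,5-lactone | O[C@]12C[C@H](OC1=O)[C@@H](OC(C)(C)O3)[C@@H]3C2 | intermediate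
13 | 3,4-O-isopropylidene-(+)-quinic acid | O[C@H]1C[C@@](O)(C(=O)O)C[C@H](O2)[C@@H]1OC2(C)C | intermediate
14 | triethylsilyl 1,5-bis-O-(triethylsilyl)-3,4-O-isopropylidene-(+)-quinate | CC[Si](CC)(CC)O[C@H]1C[C@@](O[Si](CC)(CC)CC)(C(=O)O[Si](CC)(CC)CC)C[C@H](O2)[C@@H]1OC2(C)C | intermediate
15 | 1,5-bis-O-(triethylsilyl)-3,4-O-isopropylidene-(+)-quinic acid | CC[Si](CC)(CC)O[C@H]1C[C@@](O[Si](CC)(CC)CC)(C(=O)O)C[C@H](O2)[C@@H]1OC2(C)C | intermediate
16 | tert-butyl 3,4-O-isopropylidene-(+)-quinate | O[C@H]1C[C@@](O)(C(=O)OC(C)(C)C)C[C@H](O2)[C@@H]1OC2(C)C | intermediate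
17 | tert-butyl 3,4-O-isopropylidene-5-O-(triethylsilyl)-(+)-quinate | CC[Si](CC)(CC)O[C@H]1C[C@@](O)(C(=O)OC(C)(C)C)C[C@H](O2)[C@@H]1OC2(C)C | intermediate
18 | 1,5-bis-O-(triethylsilyl)-3,4-O-isopropylidene-(+)-quinoyl chloride | CC[Si](CC)(CC)O[C@H]1C[C@@](O[Si](CC)(CC)CC)(C(=O)Cl)C[C@H](O2)[C@@H]1OC2(C)C | intermediate
19 | lithium 1-alkoxide of 17 | [Li+].CC[Si](CC)(CC)O[C@H]1C[C@@]([O-])(C(=O)OC(C)(C)C)C[C@H](O2)[C@@H]1OC2(C)C | intermediate
20 | tert-butyl 1'-O-[1,5-bis-O-(triethylsilyl)-3,4-O-isopropylidene-(+)-quinoyl]-3',4'-O-isopropylidene-5'-O-(triethylsilyl)-(+)-quinate | CC[Si](CC)(CC)O[C@H]1C[C@@](O[Si](CC)(CC)CC)(C(=O)O[C@@]2(C(=O)OC(C)(C)C)C[C@H](O[Si](CC)(CC)CC)[C@@H](O3)[C@@H](OC3(C)C)C2)C[C@H](O4)[C@@H]1OC4(C)C | intermediate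
21 | tert-butyl 1'-O-[3,4-O-isopropylidene-(+)-quinoyl]-3',4'-O-isopropylidene-(+)-quinate | O[C@H]1C[C@@](O)(C(=O)O[C@@]2(C(=O)OC(C)(C)C)C[C@H](O)[C@@H](O3)[C@@H](OC3(C)C)C2)C[C@H](O4)[C@@H]1OC4(C)C | intermediate
22 | acryloyl chloride | C=CC(=O)Cl | starting material
23 | tert-butyl 5'-O-acryloyl-1'-O-[5-O-acryloyl-3,4-O-isopropylidene-(+)-quinoyl]-3',4'-O-isopropylidene-(+)-quinate | C=CC(=O)O[C@H]1C[C@@](O)(C(=O)O[C@@]2(C(=O)OC(C)(C)C)C[C@H](OC(=O)C=C)[C@@H](O3)[C@@H](OC3(C)C)C2)C[C@H](O4)[C@@H]1OC4(C)C | intermediate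
24 | 4-bromocatechol | Oc1ccc(Br)cc1O | starting material
25 | 5-bromo-2,2-dimethyl-1,3-benzodioxole | CC1(C)Oc2ccc(Br)cc2O1 | intermediate
26 | tert-butyl 5'-O-[(E)-3-(2,2-dimethyl-1,3-benzodioxol-5-yl)prop-2-enoyl]-1'-O-{5-O-[(E)-3-(2,2-dimethyl-1,3-benzodioxol-5-yl)prop-2-enoyl]-3,4-O-isopropylidene-(+)-quinoyl}-3',4'-O-isopropylidene-(+)-quinate | O=C(/C=C/c1ccc2OC(C)(C)Oc2c1)O[C@H]1C[C@@](O)(C(=O)O[C@@]2(C(=O)OC(C)(C)C)C[C@H](OC(=O)/C=C/c3ccc4OC(C)(C)Oc4c3)[C@@H](O5)[C@@H](OC5(C)C)C2)C[C@H](O6)[C@@H]1OC6(C)C | intermediate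
27 | 5'-O-caffeoyl-1'-O-[5-O-caffeoyl-(+)-quinoyl]-(+)-quinic acid (CNP0107948.2) | O=C(/C=C/c1ccc(O)c(O)c1)O[C@H]1C[C@@](O)(C(=O)O[C@@]2(C(=O)O)C[C@H](OC(=O)/C=C/c3ccc(O)c(O)c3)[C@@H](O)[C@@H](O)C2)C[C@H](O)[C@@H]1O | target

**Step count**

Total steps: 17. Longest linear sequence: 15 steps (steps 1–8, 10–14, 16 and 17).

**Steps most likely to fail, with fallbacks**

1. Step 12. The risk is slow acyl transfer between a tertiary alkoxide and an acid chloride on a fully substituted carbon, with loss of the acid chloride on warming. The fallback changes the alcohol partner; it sets out from 15 and 12 and comes back at 21. Acid chloride 18, made from 15 as before, would acylate the exposed bridgehead hydroxyl of lactone 12 (DMAP, pyridine, ClCH2CH2Cl, 60 °C) to give ester-lactone dimer F1. LiOH (1.1 equiv, THF/H2O, 0 °C) should open only the strained lactone to give hydroxy acid dimer F2. O-tert-Butyl-N,N'-diisopropylisourea would then give tert-butyl ester dimer F3, and HF·pyridine would remove the two silyl groups to give triol 21.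

2. Step 16. The risk is incomplete twofold coupling, the second arm lagging after catalyst deactivation. The fallback builds the Cα=Cβ bonds by olefin cross-metathesis instead; it sets out from 23 and 25 and comes back at 26. Bromide 25 would be vinylated by Suzuki–Miyaura coupling (potassium vinyltrifluoroborate, PdCl2(dppf), Cs2CO3, THF/H2O, 70 °C) to 5-ethenyl-2,2-dimethyl-1,3-benzodioxole F4. Bis-acrylate 23 with excess of this styrene and the second-generation Hoveyda–Grubbs catalyst, RuCl2(H2IMes)(=CH–C6H4-2-O-i-Pr), in CH2Cl2 at 40 °C should give 26 with E geometry and loss of ethene.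

3. Step 3. The risk is polymerisation of the sensitive dienophile at the temperature butadiene requires, or insufficient facial control. The fallback drops the auxiliary and resolves; it sets out from 6 and comes back at 8, which then enters the iodolactonisation of step 4. Buta-1,3-diene 6 and commercial methyl 2-acetoxyacrylate (toluene, sealed tube, 150 °C) would give racemic methyl 1-acetoxycyclohex-3-ene-1-carboxylate F5. NaOH in aqueous MeOH would give racemic 1-hydroxycyclohex-3-ene-1-carboxylic acid F6. Crystallisation with 1-phenylethylamine of the appropriate handedness would give the (R)-acid amine salt F7, and acidification would release acid 8.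

Further compounds
F1 | step 12 | 1'-O-[1,5-bis-O-(triethylsilyl)-3,4-O-isopropylidene-(+)-quinoyl]-3',4'-O-isopropylidene-(+)-quinic acid 1',5'-lactone | CC[Si](CC)(CC)O[C@H]1C[C@@](O[Si](CC)(CC)CC)(C(=O)O[C@]23C[C@H](OC2=O)[C@@H](OC(C)(C)O4)[C@@H]4C3)C[C@H](O5)[C@@H]1OC5(C)C
F2 | step 12 | 1'-O-[1,5-bis-O-(triethylsilyl)-3,4-O-isopropylidene-(+)-quinoyl]-3',4'-O-isopropylidene-(+)-quinic acid | CC[Si](CC)(CC)O[C@H]1C[C@@](O[Si](CC)(CC)CC)(C(=O)O[C@@]2(C(=O)O)C[C@H](O)[C@@H](O3)[C@@H](OC3(C)C)C2)C[C@H](O4)[C@@H]1OC4(C)C
F3 | step 12 | tert-butyl 1'-O-[1,5-bis-O-(triethylsilyl)-3,4-O-isopropylidene-(+)-quinoyl]-3',4'-O-isopropylidene-(+)-quinate | CC[Si](CC)(CC)O[C@H]1C[C@@](O[Si](CC)(CC)CC)(C(=O)O[C@@]2(C(=O)OC(C)(C)C)C[C@H](O)[C@@H](O3)[C@@H](OC3(C)C)C2)C[C@H](O4)[C@@H]1OC4(C)C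
F4 | step 16 | 5-ethenyl-2,2-dimethyl-1,3-benzodioxole | C=Cc1ccc2OC(C)(C)Oc2c1
F5 | step 3 | methyl 1-acetoxycyclohex-3-ene-1-carboxylate (racemic) | COC(=O)C1(OC(C)=O)CC=CCC1
F6 | step 3 | 1-hydroxycyclohex-3-ene-1-carboxylic acid (racemic) | OC1(C(=O)O)CC=CCC1
F7 | step 3 | 1-phenylethylammonium (1R)-1-hydroxycyclohex-3-ene-1-carboxylate (hand of the amine not drawn) | O[C@@]1(C(=O)[O-])CC=CCC1.CC([NH3+])c1ccccc1
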